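A small charge of electrophile, 0.050 M, was fed over 2.0 min into a flask holding 1.00 equiv of nucleophile and 0.500 equiv of free base. The teal run is this same flask, followed for its first minutes.

teal run (percent of the electrophile charged)

| time / min | electrophile / % | product / % |
|---|---|---|
| 1.33 | 50.1 | 16.6 |
| 3.00 | 60.2 | 39.0 |
| 4.00 | 55.6 | 44.6 |
| 6.00 | 51.1 | 48.1 |
| 8.00 | 50.6 | 49.0 |
| 10.0 | 50.0 | 50.5 |

(each reading ± 0.3 percentage points)

- what was read earlier has a scatter of 0.3 percentage points, one standard deviation
- percentages count the whole charge, also what has not yet gone in
- the earlier runs do not show how much of nucleophile is bound; that part of a forecast is a guess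

1. part of the electrophile that has reacted at 2.0 h
2. share of the unused nucleophile that is free and not bound as protonated nucleophile, at 2.0 h

I followed one molecule of electrophile. I supposed that on meeting a nucleophile it became product and set one acid free, and that this acid then stood at a fork: it could bind a second nucleophile as protonated nucleophile, or go to the free base. The odds at such a fork are the ratio of two rates.

If the acid goes to nucleophile, each electrophile reacted costs two nucleophiles, and that makes the nucleophile the limiting reagent, counted double. So I named the stall point: the equivalents of nucleophile divided by two, as a part of the electrophile charged, 50.0%. The readings fitted it. Product read 50.5% at 10.0 min, near the stall point, and had gained 2.4 percentage points in the last 4.00 min.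

Past that point, I reckoned, the other branch must pay: for each two acids taken by the free base, one more electrophile could react. I expected the flask to stand beyond 50.0% by that amount, which I did not size from these readings.

The forecast gave 56.7% reacted (54% to 60%) and 0.3% free (0.1% to 0.9%), holding that “the released acid protonates the nucleophile in preference to the weaker free base”.

The flask gave 58.5% reacted, inside the forecast's range, and 5.65% of the unused nucleophile free, above the forecast's high end.

acid set free + free base ⇌ salt of the base (K = 53900 M⁻¹, k = 6.86 M⁻¹ min⁻¹); electrophile + nucleophile ⇌ acid set free + product (K = 0.700, k = 11.4 M⁻¹ min⁻¹); nucleophile + acid set free ⇌ protonated nucleophile, settled at all times (K = 31800 M⁻¹) At 2.00 h the flask stood 8.5 points past the stall point, with free nucleophile at 2.3% of its charge and c(salt of the base) = 0.00915 M. The neighbour charged with 1.70 equiv of nucleophile has its stall point at 85.0%. It reached 87.8%, which is 2.8 points past that point, with c(salt of the base) = 0.00608 M.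

The numbers in the tables were generated by integration with constants of no real substance; noise was put on by code.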